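## Structural features

The target is a trans-fused hydroazulene (daucane): cyclopentane ring A (C1–C5) shares the C1–C5 bond with cycloheptane ring B (C1, C5–C10). Six stereocentres are crowded on this frame: quaternary C1 (CH3-15, R), the tertiary isopropyl carbinol C4 (R), C5–H (S), the ester carbon C6 (S) and the cis-epoxide carbons C8 (R, CH3-14) and C9 (S). C1, C5, C4 and C6 are contiguous; CH3-15 and the C4 hydroxyl lie on the β face, whereas H-5, the C6 oxygen and the epoxide oxygen lie on the α face. The fragile groups are the trisubstituted epoxide (acid, and transannular attack by the C4 hydroxyl), the tertiary alcohol (dehydration) and the aryl ester next to a free phenol. The real difficulty is the quaternary ring-fusion carbon C1 next to the trans-fusion hydrogen, together with oxygenation of ring B on one face. Ring B is functionalised at C5–C6 and at C8–C9 with only the CH2 C7 between them, which is a cyclohepta-1,4-diene in disguise. That pattern is the retron of a cis-divinylcyclopropane Cope rearrangement (cyclopropane C6–C7–C8, new bond C1–C10). A ketone kept at C4 then leaves C5=C6 as an enone, ready to receive the C6 oxygen, the C5 hydrogen and finally the isopropyl group.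

## Logic of the disconnections

25 ⇒ 24. The O–Si bond on the phenol is cut last. A free phenol would compete in the acylation, so it is carried masked. The forward step must spare the ester and the epoxide, which calls for buffered fluoride.

24 ⇒ 19 + 23 (23 from 22, 22 from 20). The acyl C–O bond at C6 is cut. This removes the whole aromatic part and leaves a purely sesquiterpenoid core. The forward acylation must take the secondary C6 hydroxyl and not the tertiary C4 hydroxyl, under basic conditions that the epoxide tolerates.

19 ⇒ 18. Both C–O bonds of the epoxide (C8–O, C9–O) are cut. The C6 hydroxyl is homoallylic to C8=C9 and sits on the α face, the face the epoxide oxygen must occupy, so it can deliver the oxidant. Two stereocentres disappear. The demand is that the epoxidation precedes esterification and stays neutral.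

18 ⇒ 16 (through 17). The C4–isopropyl bond is cut, turning the tertiary carbinol into a ketone plus an isopropyl nucleophile. One stereocentre and three carbons are removed. The forward addition must be non-basic, must come from the α face (anti to CH3-15), and needs the C6 oxygen masked by a small group that falls off on work-up.

16 ⇒ 15 ⇒ 14 ⇒ 13. After the O–Si bond, the C5–H bond and the C6–O bond are traced to an α,β-epoxy ketone and that to the enone C5=C6. Formally this is the hydration of the enone. Two more stereocentres vanish and 13 retains only C1. The forward steps need a nucleophilic oxidant that ignores C8=C9 and closes on the α face, then reductive C5–O cleavage with α protonation at C5.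

13 ⇒ 12. The C1–C10 bond is cut and C6–C8 re-formed (retro-Cope). Ring B collapses to a cyclopropane and the quaternary stereocentre is exchanged for two cyclopropane stereocentres that are easy to set. The forward step needs the two alkenyl groups cis and heat without stereomutation.

12 ⇒ 6 + 9. The C5–C6 bond between the enone α-carbon and the cyclopropane is cut. Two small fragments of comparable size result. The forward coupling must retain configuration at the cyclopropyl carbon and tolerate a tetrasubstituted alkene.

9 ⇒ 7. The C–Br bond is cut, leading to a commercial enone. The halogen must go regioselectively to the α-carbon.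

6 ⇒ 5 ⇒ 4. The C9=C10 bond is cut (methylenation), then the oxidation level is adjusted. The vinyl group is reduced to a hydroxymethyl handle that directs the cyclopropanation. The forward steps must not touch the cyclopropyl iodide.

4 ⇒ 3. The C6–C7 and C7–C8 bonds are cut (methylene transfer). Both cyclopropane stereocentres disappear into alkene geometry. The forward step must be enantioselective and stereospecific.

3 ⇒ 1. The C8–CH3 and C6–I bonds are cut. Both come from one anti carbometalation–iodination of a three-carbon alkyne, which fixes iodine cis to the hydroxymethyl group.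

22 ⇒ 20. The O–Si bond is cut, leading to the commercial hydroxy acid. Only the phenol is to stay silylated.

## Other disconnections considered

Alternative 1: The cut runs through C1–C10 and C4–C5 at once, back to the acyclic ester A1. Forward, acid would ionise the (2Z)-allylic alcohol of A1, the (6E)-alkene would attack at C1 while the terminal alkene captures C5 anti. A 1,2-hydride shift and capture of the C4 cation by the ester carbonyl, then water, would give A2. In its favour: it is the shortest conceivable route, and A2 already carries the C6 ester and the C4 hydroxyl, with C1, C4 and C5 set in one step. On step economy it would be clearly better than the chosen plan. Against it: ring B must close at the more substituted alkene carbon in competition with the usual six-membered closure, the allyl cation can lose its geometry, and elimination competes at every cationic stage. A single stereocentre in a flexible chain must control three new ones. Mechanistically the chosen pericyclic step has one channel where the cascade has many. Both plans leave C8=C9 for a late epoxidation, an equal point, but in A2 the C6 oxygen is already acylated, so no hydroxyl remains to direct the epoxide to the α face.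

Alternative 2: The cut is C6–C7, back to the aldehyde–allylsilane A4, whose ring A comes from the chiral-pool alcohol A3. Forward, SnCl4 would activate the C6 aldehyde, C7 of the allylsilane would attack it, and loss of silicon from C9 would place the alkene at C8=C9, giving A5. In its favour: the C4 carbinol with its isopropyl group is bought, not made, which is better than the chosen plan, where the C4 face selectivity is a risk. A5 equals 18 apart from a silyl group, so the endgames are equal. Against it: C1 and C5 must be built on the contracted ring next to a tertiary silyl ether, and a secondary allylsilane has to be carried in the side chain. The seven-membered closure is entropically less favoured than a strain-driven ring expansion, and the C6 configuration is not assured. The route to A4 is expected to be longer than the route to 12.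

Alternative 3: The cut is C5–C6 and C5–C1, a one-carbon insertion into the Birch diene A7 made from the arene A6. Forward, dibromocarbene (CHBr3, KOt-Bu) would add to the enol ether double bond of A7 and the dibromocyclopropane would open with loss of bromide to give A8. In its favour: ring B with the C6 oxygen, CH3-14 on C8=C9 and CH3-15 on C1 arrives in two steps from a cheap arene. This is better than the chosen plan in cost and in speed to ring B, and the vinyl bromide is a handle at C5. Against it: A8 is achiral, so the absolute configuration must come from a later asymmetric conjugate addition that creates quaternary C1 on a β,β-disubstituted bromo enone. Ring A with C4 and C5 must then be annulated, and the skipped dienone is prone to move into conjugation. The chosen plan instead transfers chirality from a cyclopropane made by an established asymmetric method. Overall step count is expected to be no lower.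

Key step: step 7

Assumption (remark on the chemistry): the (4R,5R) dioxaborolane ligand is taken to deliver methylene to the face of 3 that gives (1R,2R)-4, by analogy with its usual sense for allylic alcohols. If the sense is opposite, the (4S,5S) ligand is used with no other change. Atom labels follow daucane numbering; the cyclopropane stereocentres keep the same spatial arrangement from 4 to 12, and descriptor changes in 10 are formal.

## Steps

Step 1
Reactants: 1 prop-2-yn-1-ol (propargyl alcohol)
Product: 3 (Z)-3-iodo-2-methylprop-2-en-1-ol, via alkenylmagnesium alkoxide chelate 2 (not isolated)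
Conditions: MeMgBr (3 equiv), CuI (10 mol%), Et2O/THF, −10 °C → rt; then I2, −10 °C; aq. NH4Cl
Reagents that add atoms: methylmagnesium bromide, C[Mg]Br; iodine, II
Why: Copper-catalysed anti carbomagnesiation of the propargylic alkoxide places CH3 on the internal carbon and magnesium on the terminal carbon inside a five-membered chelate. Iodinolysis with retention therefore gives iodine cis to CH2OH, the geometry that later makes the two alkenyl groups cis.

Step 2
Reactants: 3 (Z)-3-iodo-2-methylprop-2-en-1-ol
Product: 4 [(1R,2R)-2-iodo-1-methylcyclopropyl]methanol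
Conditions: Zn(CH2I)2·DME (from Et2Zn, CH2I2, DME), (4R,5R)-2-butyl-N,N,N',N'-tetramethyl-1,3,2-dioxaborolane-4,5-dicarboxamide (1.2 equiv), CH2Cl2, −10 °C → rt
Reagents that add atoms: diiodomethane, ICI
Why: Dioxaborolane-controlled asymmetric Simmons–Smith cyclopropanation: the zinc alkoxide bound to the chiral boronate delivers CH2 (C7) to one face of the alkene. The addition is stereospecific, so iodine and CH2OH stay cis and both cyclopropane stereocentres (C6, C8) are set here.

Step 3
Reactants: 4 [(1R,2R)-2-iodo-1-methylcyclopropyl]methanol
Product: 5 (1R,2R)-2-iodo-1-methylcyclopropane-1-carbaldehyde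
Conditions: Dess–Martin periodinane, NaHCO3, CH2Cl2, 0 °C → rt; used as a concentrated solution (volatile)
Reagents that add atoms: none
Why: Buffered periodinane oxidation of a primary alcohol; the α-carbon is quaternary, so the aldehyde cannot epimerise, and the cyclopropyl iodide is inert.

Step 4
Reactants: 5 (1R,2R)-2-iodo-1-methylcyclopropane-1-carbaldehyde
Product: 6 (1R,2R)-1-ethenyl-2-iodo-1-methylcyclopropane
Conditions: Ph3PCH3Br, KN(SiMe3)2, Et2O, 0 °C; then 5, −78 °C → rt; pentane/silica plug; kept as an assayed Et2O solution (volatile)
Reagents that add atoms: methyltriphenylphosphonium bromide, C[P+](c1ccccc1)(c1ccccc1)c1ccccc1.[Br-]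
Why: Wittig methylenation of a non-enolisable aldehyde adds C10 and leaves both stereocentres untouched.

Step 5
Reactants: 7 3-methylcyclopent-2-en-1-one
Product: 9 2-bromo-3-methylcyclopent-2-en-1-one, via 2,3-dibromo-3-methylcyclopentan-1-one 8 (not isolated)
Conditions: Br2, CH2Cl2, 0 °C; then Et3N, 0 °C → rt
Reagents that add atoms: bromine, BrBr
Why: Bromine addition to the enone followed by amine-induced loss of HBr from the acidic α-position gives the α-bromo enone regioselectively.

Step 6
Reactants: 6 (1R,2R)-1-ethenyl-2-iodo-1-methylcyclopropane; 9 2-bromo-3-methylcyclopent-2-en-1-one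
Product: 12 2-[(1R,2R)-2-ethenyl-2-methylcyclopropyl]-3-methylcyclopent-2-en-1-one, via cyclopropyllithium 10 (not isolated), via cyclopropylzinc chloride 11 (not isolated)
Conditions: t-BuLi (2 equiv), Et2O, −78 °C; ZnCl2 (THF), −78 °C → rt; then 9, Pd(PPh3)4 (5 mol%), THF, rt → 40 °C
Reagents that add atoms: none
Why: Iodine–lithium exchange, transmetalation to zinc and Negishi coupling all proceed with retention at the configurationally stable cyclopropyl carbon, so the cyclopentenyl and vinyl groups end up cis. The α-bromo enone undergoes oxidative addition to zerovalent palladium readily, and any 13 already formed on warming is carried forward.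

Step 7
Reactants: 12 2-[(1R,2R)-2-ethenyl-2-methylcyclopropyl]-3-methylcyclopent-2-en-1-one
Product: 13 (3aR)-3a,6-dimethyl-3,3a,4,7-tetrahydroazulen-1(2H)-one
Conditions: toluene (0.05 M, degassed), BHT (cat.), 110 °C, sealed tube
Reagents that add atoms: none
Why: A concerted [3,3]-sigmatropic shift (divinylcyclopropane–cycloheptadiene Cope rearrangement) passes through the boat transition state in which the cyclopentenyl C5=C1 and the vinyl C9=C10 both lie under the cyclopropane; C1–C10 forms as C6–C8 breaks and the π bonds move to C5=C6 and C8=C9. The closest known reaction type is the thermal rearrangement of cis-2-vinylcyclopropyl cycloalkenes with an inward methyl at the ring terminus, which builds angular-methyl hydroazulenes on heating in hydrocarbon solvents. Ring B is closed not by an ionic cyclisation but by expansion of the three-membered ring to the seven-membered ring, paid for by cyclopropane strain while the ketone stays conjugated (C4=O with C5=C6). The one new stereocentre, C1, is controlled by the (1R,2R) cyclopropane: in the boat geometry C10 can reach only the face of C5=C1 turned toward it, which gives (R)-C1 with CH3-15 β. The selectivity needed is complete suprafacial transfer without stereomutation of the cyclopropane; it is secured by the cis geometry fixed in step 1 and by staying near 110 °C, below the range where homolysis of C6–C8 competes. The inward CH3-15 meets the endo hydrogen of C7 in the transition state, which is why heating is needed at all. No alkyl C–H sits cis to an alkenyl group on the ring (CH3-14 is trans to the cyclopentenyl group), so the homodienyl 1,5-hydrogen shift has no entry.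

Step 8
Reactants: 13 (3aR)-3a,6-dimethyl-3,3a,4,7-tetrahydroazulen-1(2H)-one
Product: 14 (3aR,8S,8aR)-8,8a-epoxy-3a,6-dimethyl-3,3a,4,7,8,8a-hexahydroazulen-1(2H)-one (5α,6α-epoxide in daucane numbering)
Conditions: t-BuOOH (decane, 2 equiv), DBU (1.1 equiv), CH2Cl2, 0 °C → rt
Reagents that add atoms: tert-butyl hydroperoxide, CC(C)(C)OO
Why: Weitz–Scheffer nucleophilic epoxidation: the peroxide anion adds reversibly to C6 and the enolate closes at C5, which should occur on the α face, anti to CH3-15 on the adjacent quaternary C1, setting C6 (S) with oxygen α. The electron-rich C8=C9 alkene is inert to a nucleophilic oxidant.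

Step 9
Reactants: 14 (3aR,8S,8aR)-8,8a-epoxy-3a,6-dimethyl-3,3a,4,7,8,8a-hexahydroazulen-1(2H)-one
Product: 15 (3aR,8S,8aS)-8-hydroxy-3a,6-dimethyl-3,3a,4,7,8,8a-hexahydroazulen-1(2H)-one
Conditions: SmI2 (2.5 equiv), THF/MeOH, −90 °C; pH 7 buffer
Reagents that add atoms: none
Why: SmI2 reduces the ketone to a ketyl that expels the α C5–O bond, leaving the C6–O stereocentre untouched. The resulting samarium enolate should be protonated at C5 on the α face, anti to CH3-15 and next to the α-face samarium alkoxide that carries methanol, giving the trans ring fusion; the low temperature suppresses β-elimination.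

Step 10
Reactants: 15 (3aR,8S,8aS)-8-hydroxy-3a,6-dimethyl-3,3a,4,7,8,8a-hexahydroazulen-1(2H)-one
Product: 16 (3aR,8S,8aS)-3a,6-dimethyl-8-[(trimethylsilyl)oxy]-3,3a,4,7,8,8a-hexahydroazulen-1(2H)-one
Conditions: 1-(trimethylsilyl)imidazole, CH2Cl2, 0 °C → rt; cold aqueous wash, used crude
Reagents that add atoms: 1-(trimethylsilyl)imidazole, C[Si](C)(C)n1ccnc1
Why: Neutral silyl transfer caps the secondary hydroxyl without the base or acid that would epimerise C5 or dehydrate the β-hydroxy ketone. The small silyl group keeps the α face of C4 open and is removed in the next work-up.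

Step 11
Reactants: 16 (3aR,8S,8aS)-3a,6-dimethyl-8-[(trimethylsilyl)oxy]-3,3a,4,7,8,8a-hexahydroazulen-1(2H)-one
Product: 18 (3R,3aS,4S,8aR)-6,8a-dimethyl-3-(propan-2-yl)-1,2,3,3a,4,5,8,8a-octahydroazulene-3,4-diol, via silyl ether carbinol 17 (not isolated)
Conditions: i-PrMgCl (3 equiv), CeCl3 (anhydrous, 3 equiv), THF, −78 → −20 °C; then 10% aq. citric acid, MeOH, 0 °C
Reagents that add atoms: isopropylmagnesium chloride, CC(C)[Mg]Cl
Why: The organocerium reagent adds to the ketone with little enolisation or hydride transfer. Attack from the α face, anti to the 1,3-related axial CH3-15, puts the isopropyl group α and the hydroxyl β (4R); mild acid in the work-up removes the trimethylsilyl group.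

Step 12
Reactants: 18 (3R,3aS,4S,8aR)-6,8a-dimethyl-3-(propan-2-yl)-1,2,3,3a,4,5,8,8a-octahydroazulene-3,4-diol
Product: 19 (3R,3aS,4S,6R,7S,8aR)-6,7-epoxy-6,8a-dimethyl-3-(propan-2-yl)decahydroazulene-3,4-diol (8α,9α-epoxide in daucane numbering)
Conditions: VO(acac)2 (5 mol%), t-BuOOH (decane, 1.5 equiv), CH2Cl2, 0 °C → rt
Reagents that add atoms: tert-butyl hydroperoxide, CC(C)(C)OO
Why: Hydroxyl-directed epoxidation: the vanadate ester of the homoallylic C6 hydroxyl delivers oxygen to the syn (α) face of C8=C9, setting C8 (R) and C9 (S). The tertiary C4 hydroxyl is on the opposite face and too remote to direct.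

Step 13
Reactants: 20 4-hydroxybenzoic acid
Product: 22 4-[(tert-butyldimethylsilyl)oxy]benzoic acid, via bis-silylated acid 21 (not isolated)
Conditions: TBSCl (2.5 equiv), imidazole, DMF, rt; then AcOH/THF/H2O, rt
Reagents that add atoms: tert-butyldimethylsilyl chloride, CC(C)(C)[Si](C)(C)Cl
Why: Exhaustive silylation followed by selective hydrolysis of the far more labile silyl ester leaves only the phenol protected.

Step 14
Reactants: 19 (3R,3aS,4S,6R,7S,8aR)-6,7-epoxy-6,8a-dimethyl-3-(propan-2-yl)decahydroazulene-3,4-diol; 22 4-[(tert-butyldimethylsilyl)oxy]benzoic acid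
Product: 24 (3R,3aS,4S,6R,7S,8aR)-6,7-epoxy-3-hydroxy-6,8a-dimethyl-3-(propan-2-yl)decahydroazulen-4-yl 4-[(tert-butyldimethylsilyl)oxy]benzoate, via 4-[(tert-butyldimethylsilyl)oxy]benzoyl chloride 23 (not isolated)
Conditions: 22, (COCl)2, DMF (cat.), CH2Cl2, 0 °C → rt, evaporate; then 19, Et3N, DMAP, CH2Cl2, 0 °C → rt
Reagents that add atoms: none
Why: DMAP-catalysed acylation by the acid chloride takes the secondary C6 hydroxyl and leaves the hindered tertiary C4 hydroxyl; the basic medium keeps the epoxide intact.

Step 15
Reactants: 24 (3R,3aS,4S,6R,7S,8aR)-6,7-epoxy-3-hydroxy-6,8a-dimethyl-3-(propan-2-yl)decahydroazulen-4-yl 4-[(tert-butyldimethylsilyl)oxy]benzoate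
Product: 25 (3R,3aS,4S,6R,7S,8aR)-6,7-epoxy-3-hydroxy-6,8a-dimethyl-3-(propan-2-yl)decahydroazulen-4-yl 4-hydroxybenzoate
Conditions: Bu4NF (1.1 equiv), AcOH (1.1 equiv), THF, 0 °C
Reagents that add atoms: none
Why: Fluoride cleaves the aryl silyl ether within minutes; the acetic acid buffer prevents phenoxide- or alkoxide-driven acyl transfer and spares the epoxide.

## Compound list

1 | prop-2-yn-1-ol | C#CCO | starting material
2 | 4-methyl-2,5-dihydro-1,2-oxamagnesole (alkenylmagnesium alkoxide chelate) | CC1=C[Mg]OC1 | intermediate
3 | (Z)-3-iodo-2-methylprop-2-en-1-ol | OC/C(C)=C\I | intermediate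
4 | [(1R,2R)-2-iodo-1-methylcyclopropyl]methanol | I[C@@H]1C[C@]1(C)CO | intermediate
5 | (1R,2R)-2-iodo-1-methylcyclopropane-1-carbaldehyde | I[C@@H]1C[C@]1(C)C=O | intermediate
6 | (1R,2R)-1-ethenyl-2-iodo-1-methylcyclopropane | I[C@@H]1C[C@]1(C)C=C | intermediate
7 | 3-methylcyclopent-2-en-1-one | CC1=CC(=O)CC1 | starting material
8 | 2,3-dibromo-3-methylcyclopentan-1-one | CC1(Br)CCC(=O)C1Br | intermediate
9 | 2-bromo-3-methylcyclopent-2-en-1-one | CC1=C(Br)C(=O)CC1 | intermediate
10 | [(1R,2S)-2-ethenyl-2-methylcyclopropyl]lithium | [Li][C@@H]1C[C@]1(C)C=C | intermediate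
11 | chloro[(1R,2R)-2-ethenyl-2-methylcyclopropyl]zinc | Cl[Zn][C@@H]1C[C@]1(C)C=C | intermediate
12 | 2-[(1R,2R)-2-ethenyl-2-methylcyclopropyl]-3-methylcyclopent-2-en-1-one | O=C1CCC(C)=C1[C@@H]1C[C@]1(C)C=C | intermediate
13 | (3aR)-3a,6-dimethyl-3,3a,4,7-tetrahydroazulen-1(2H)-one | O=C1CC[C@]2(C)CC=C(C)CC=C12 | intermediate
14 | (3aR,8S,8aR)-8,8a-epoxy-3a,6-dimethyl-3,3a,4,7,8,8a-hexahydroazulen-1(2H)-one | O=C1CC[C@]2(C)CC=C(C)C[C@@H]3O[C@]123 | intermediate
15 | (3aR,8S,8aS)-8-hydroxy-3a,6-dimethyl-3,3a,4,7,8,8a-hexahydroazulen-1(2H)-one | O=C1CC[C@]2(C)CC=C(C)C[C@H](O)[C@@H]12 | intermediate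
16 | (3aR,8S,8aS)-3a,6-dimethyl-8-[(trimethylsilyl)oxy]-3,3a,4,7,8,8a-hexahydroazulen-1(2H)-one | O=C1CC[C@]2(C)CC=C(C)C[C@H](O[Si](C)(C)C)[C@@H]12 | intermediate
17 | (3R,3aS,4S,8aR)-6,8a-dimethyl-3-(propan-2-yl)-4-[(trimethylsilyl)oxy]-1,2,3,3a,4,5,8,8a-octahydroazulen-3-ol | CC(C)[C@]1(O)CC[C@]2(C)CC=C(C)C[C@H](O[Si](C)(C)C)[C@H]21 | intermediate
18 | (3R,3aS,4S,8aR)-6,8a-dimethyl-3-(propan-2-yl)-1,2,3,3a,4,5,8,8a-octahydroazulene-3,4-diol | CC(C)[C@]1(O)CC[C@]2(C)CC=C(C)C[C@H](O)[C@H]21 | intermediate
19 | (3R,3aS,4S,6R,7S,8aR)-6,7-epoxy-6,8a-dimethyl-3-(propan-2-yl)decahydroazulene-3,4-diol | CC(C)[C@]1(O)CC[C@]2(C)C[C@@H]3O[C@]3(C)C[C@H](O)[C@H]21 | intermediate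
20 | 4-hydroxybenzoic acid | OC(=O)c1ccc(O)cc1 | starting material
21 | tert-butyldimethylsilyl 4-[(tert-butyldimethylsilyl)oxy]benzoate | CC(C)(C)[Si](C)(C)OC(=O)c1ccc(O[Si](C)(C)C(C)(C)C)cc1 | intermediate
22 | 4-[(tert-butyldimethylsilyl)oxy]benzoic acid | OC(=O)c1ccc(O[Si](C)(C)C(C)(C)C)cc1 | intermediate
23 | 4-[(tert-butyldimethylsilyl)oxy]benzoyl chloride | ClC(=O)c1ccc(O[Si](C)(C)C(C)(C)C)cc1 | intermediate
24 | (3R,3aS,4S,6R,7S,8aR)-6,7-epoxy-3-hydroxy-6,8a-dimethyl-3-(propan-2-yl)decahydroazulen-4-yl 4-[(tert-butyldimethylsilyl)oxy]benzoate | CC(C)[C@]1(O)CC[C@]2(C)C[C@@H]3O[C@]3(C)C[C@H](OC(=O)c3ccc(O[Si](C)(C)C(C)(C)C)cc3)[C@H]21 | intermediate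
25 | (3R,3aS,4S,6R,7S,8aR)-6,7-epoxy-3-hydroxy-6,8a-dimethyl-3-(propan-2-yl)decahydroazulen-4-yl 4-hydroxybenzoate | CC(C)[C@]1(O)CC[C@]2(C)C[C@@H]3O[C@]3(C)C[C@H](OC(=O)c3ccc(O)cc3)[C@H]21 | target

## Step count and least certain steps

Total: 15 steps. Longest linear sequence: 13 steps (1, 2, 3, 4, 6, 7, 8, 9, 10, 11, 12, 14, 15) from prop-2-yn-1-ol.

Step 7 (key step). The rearrangement may be sluggish because of the inward methyl. The temperature would then have to rise into the range where reversible homolysis of C6–C8 scrambles the cyclopropane and erodes enantiopurity, and long heating could also move the skipped diene into conjugation through the dienol. The fallback stores the stereochemical information in a second, sentinel stereocentre at C4, so that any leakage shows up as separable diastereomers, and no enone is present during heating. It sets out from 9, which is reduced (Corey–Bakshi–Shibata reduction with (R)-1-methyl-3,3-diphenyltetrahydro-1H,3H-pyrrolo[1,2-c][1,3,2]oxazaborole and BH3·SMe2; either antipode would serve) to (1S)-2-bromo-3-methylcyclopent-2-en-1-ol F1. Silylation (TBSCl, imidazole) gives {[(1S)-2-bromo-3-methylcyclopent-2-en-1-yl]oxy}(tert-butyl)dimethylsilane F2. Negishi coupling with 11 as in step 6 gives tert-butyl({(1S)-2-[(1R,2R)-2-ethenyl-2-methylcyclopropyl]-3-methylcyclopent-2-en-1-yl}oxy)dimethylsilane F3. Heating gives tert-butyl{[(1S,3aR)-3a,6-dimethyl-1,2,3,3a,4,7-hexahydroazulen-1-yl]oxy}dimethylsilane F4, from which a C1 epimer, if present, is removed by chromatography. Bu4NF then gives (1S,3aR)-3a,6-dimethyl-1,2,3,3a,4,7-hexahydroazulen-1-ol F5, and MnO2 oxidation comes back to the route at 13.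

Step 9. Two processes threaten this step: loss of the C6 oxygen by β-elimination from the samarium aldolate, and proton transfer to the β face of C5, which would give the cis-fused ketone. The preceding step 8 carries a related hazard, base-induced migration of the skipped diene. The fallback makes the C6–O and C5–H bonds by conjugate borylation and so avoids peroxide, amidine base and aldolate altogether. It sets out from 13: copper-catalysed β-borylation (CuCl, NaOt-Bu, bis[2-(diphenylphosphino)phenyl] ether, B2pin2, MeOH, THF) gives (3aR,8S,8aR)-3a,6-dimethyl-8-(4,4,5,5-tetramethyl-1,3,2-dioxaborolan-2-yl)-3,3a,4,7,8,8a-hexahydroazulen-1(2H)-one F6, and oxidation with NaBO3·4H2O, which retains configuration at C6, comes back to the route at 15.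

Step 11. The branched Grignard-derived reagent may transfer hydride or enolise the ketone next to a tertiary centre instead of adding, and attack past the angular methyl on the β face would give the C4 epimer. The fallback uses an sp2 nucleophile with no β-hydrogen and a smaller steric demand. It sets out from 16: isopropenylmagnesium bromide with CeCl3 gives (3S,3aS,4S,8aR)-6,8a-dimethyl-3-(prop-1-en-2-yl)-4-[(trimethylsilyl)oxy]-1,2,3,3a,4,5,8,8a-octahydroazulen-3-ol F7 (same spatial arrangement as 17; the descriptor at the carbinol changes formally). Selective hydrogenation of the 1,1-disubstituted alkene over the trisubstituted one (H2, RhCl(PPh3)3) comes back to the route at 17, which is desilylated to 18 as in step 11.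

Step 6. Transmetalation to palladium and reductive elimination at a carbon flanked by a carbonyl and a methyl-bearing alkene carbon may be slow, so that protonolysis or homocoupling of the cyclopropylzinc wins. The fallback changes the nucleophile to an isolable boron reagent. It sets out from 6: exchange to 10 as before, then quenching with 2-isopropoxy-4,4,5,5-tetramethyl-1,3,2-dioxaborolane gives 2-[(1R,2S)-2-ethenyl-2-methylcyclopropyl]-4,4,5,5-tetramethyl-1,3,2-dioxaborolane F8, which can be purified and stored. Suzuki–Miyaura coupling with 9 (Pd(OAc)2, 2-dicyclohexylphosphino-2',6'-dimethoxybiphenyl, K3PO4, toluene/H2O, 80 °C) comes back to the route at 12; any 13 formed at this temperature is carried on.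

Step 12. Direction by a homoallylic hydroxyl may be slow, and the Lewis-acidic vanadium could then open the new epoxide by transannular attack of the C4 hydroxyl. The fallback reverses the order and relies on substrate control. It sets out from 18: acylation with 23 as in step 14 gives (3R,3aS,4S,8aR)-3-hydroxy-6,8a-dimethyl-3-(propan-2-yl)-1,2,3,3a,4,5,8,8a-octahydroazulen-4-yl 4-[(tert-butyldimethylsilyl)oxy]benzoate F9. Epoxidation with dimethyldioxirane in acetone at 0 °C, under neutral conditions and with the β face shielded by CH3-15, comes back to the route at 24. This face selectivity is less secure than hydroxyl direction, which is why it is the reserve.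

## Further compounds

F1 | step 7 | (1S)-2-bromo-3-methylcyclopent-2-en-1-ol | O[C@H]1CCC(C)=C1Br
F2 | step 7 | {[(1S)-2-bromo-3-methylcyclopent-2-en-1-yl]oxy}(tert-butyl)dimethylsilane | CC(C)(C)[Si](C)(C)O[C@H]1CCC(C)=C1Br
F3 | step 7 | tert-butyl({(1S)-2-[(1R,2R)-2-ethenyl-2-methylcyclopropyl]-3-methylcyclopent-2-en-1-yl}oxy)dimethylsilane | CC(C)(C)[Si](C)(C)O[C@H]1CCC(C)=C1[C@@H]1C[C@]1(C)C=C
F4 | step 7 | tert-butyl{[(1S,3aR)-3a,6-dimethyl-1,2,3,3a,4,7-hexahydroazulen-1-yl]oxy}dimethylsilane | CC(C)(C)[Si](C)(C)O[C@H]1CC[C@]2(C)CC=C(C)CC=C12
F5 | step 7 | (1S,3aR)-3a,6-dimethyl-1,2,3,3a,4,7-hexahydroazulen-1-ol | O[C@H]1CC[C@]2(C)CC=C(C)CC=C12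
F6 | step 9 | (3aR,8S,8aR)-3a,6-dimethyl-8-(4,4,5,5-tetramethyl-1,3,2-dioxaborolan-2-yl)-3,3a,4,7,8,8a-hexahydroazulen-1(2H)-one | O=C1CC[C@]2(C)CC=C(C)C[C@H](B3OC(C)(C)C(C)(C)O3)[C@@H]12
F7 | step 11 | (3S,3aS,4S,8aR)-6,8a-dimethyl-3-(prop-1-en-2-yl)-4-[(trimethylsilyl)oxy]-1,2,3,3a,4,5,8,8a-octahydroazulen-3-ol | CC(=C)[C@]1(O)CC[C@]2(C)CC=C(C)C[C@H](O[Si](C)(C)C)[C@H]21
F8 | step 6 | 2-[(1R,2S)-2-ethenyl-2-methylcyclopropyl]-4,4,5,5-tetramethyl-1,3,2-dioxaborolane | CC1(C)OB(OC1(C)C)[C@@H]1C[C@]1(C)C=C
F9 | step 12 | (3R,3aS,4S,8aR)-3-hydroxy-6,8a-dimethyl-3-(propan-2-yl)-1,2,3,3a,4,5,8,8a-octahydroazulen-4-yl 4-[(tert-butyldimethylsilyl)oxy]benzoate | CC(C)[C@]1(O)CC[C@]2(C)CC=C(C)C[C@H](OC(=O)c3ccc(O[Si](C)(C)C(C)(C)C)cc3)[C@H]21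
A1 | alternative 1 | (2Z,5S,6E)-1-hydroxy-3,7,11-trimethyldodeca-2,6,10-trien-5-yl 4-(acetyloxy)benzoate | OC/C=C(/C)C[C@H](OC(=O)c1ccc(OC(C)=O)cc1)/C=C(\C)CCC=C(C)C
A2 | alternative 1 | ferutinin 4'-O-acetate (4-hydroxydauc-8-en-6-yl 4-acetoxybenzoate) | CC(C)[C@]1(O)CC[C@]2(C)CC=C(C)C[C@H](OC(=O)c3ccc(OC(C)=O)cc3)[C@H]21
A3 | alternative 2 | (S)-terpinen-4-ol, (1S)-4-methyl-1-(propan-2-yl)cyclohex-3-en-1-ol | CC(C)[C@]1(O)CCC(C)=CC1
A4 | alternative 2 | 2-methyl-2-[3-methyl-2-(trimethylsilyl)but-3-en-1-yl]-5-(propan-2-yl)-5-[(triethylsilyl)oxy]cyclopentane-1-carbaldehyde (ring configuration as in A5; silyl-bearing carbon unspecified) | CC(C)[C@]1(O[Si](CC)(CC)CC)CC[C@](C)(CC([Si](C)(C)C)C(C)=C)[C@H]1C=O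
A5 | alternative 2 | dauc-8-ene-4,6-diol 4-triethylsilyl ether | CC(C)[C@]1(O[Si](CC)(CC)CC)CC[C@]2(C)CC=C(C)C[C@H](O)[C@H]21
A6 | alternative 3 | 2,5-dimethylanisole | COc1cc(C)ccc1C
A7 | alternative 3 | 1-methoxy-2,5-dimethylcyclohexa-1,4-diene | COC1=C(C)CC=C(C)C1
A8 | alternative 3 | 2-bromo-3,6-dimethylcyclohepta-2,5-dien-1-one | O=C1CC(C)=CCC(C)=C1Br
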